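The lower dihydroflavonol ring is made last, by contraction of a seven-membered acetal. The disconnection is C2–C3 of that pyranone: C2 is benzylic to the catechol B ring and bound to the ring oxygen O1, so it supports a cation, and C3 is the α-carbon of the C4 ketone and carries the hydroxyl oxygen. Tying that oxygen to C2 gives a 2-aryl-1,3-benzodioxepin-5-one, reached by acetalisation of an α-ketol with 3,4-bis(benzyloxy)benzaldehyde. A chiral Brønsted acid opens the acetal and the enediol recloses through carbon, which forms C2–C3, the pyranone, both stereocentres and the free 3-OH at once. The upper unit is bought as (−)-epicatechin.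

Key step: step 8

Assumption: the sense of induction of the chiral acid in step 8 cannot be predicted with certainty; whichever catalyst antipode delivers the drawn diastereomer in the presence of the resident flavan unit is to be used.

Step 1
Reactants: 1 (−)-epicatechin
Product: 2 5,7,3',4'-tetra-O-benzyl-(−)-epicatechin
Conditions: BnBr (4.4 equiv), K2CO3, DMF, 0 °C → rt
Reagents that add atoms: benzyl bromide, BrCc1ccccc1
Why: Williamson etherification: carbonate ionises only the four phenols, which are benzylated, while the secondary 3-OH stays free and C2/C3 are untouched.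

Step 2
Reactants: 2 5,7,3',4'-tetra-O-benzyl-(−)-epicatechin
Product: 3 8-bromo-5,7,3',4'-tetra-O-benzyl-(−)-epicatechin
Conditions: NBS (1.0 equiv), CH2Cl2, −78 °C → rt
Reagents that add atoms: N-bromosuccinimide, O=C1CCC(=O)N1Br
Why: Electrophilic aromatic bromination (SEAr) of the phloroglucinol-type A ring should go to C8, which is flanked by O1 and one benzyloxy group and is less hindered than C6; the bromine caps this ring against self-condensation in step 5 and is removed in step 9.

Step 3
Reactants: 3 8-bromo-5,7,3',4'-tetra-O-benzyl-(−)-epicatechin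
Product: 4 8-bromo-3,5,7,3',4'-penta-O-benzyl-(−)-epicatechin
Conditions: NaH, BnBr, Bu4NI (cat.), DMF, 0 °C → rt
Reagents that add atoms: benzyl bromide, BrCc1ccccc1
Why: Williamson etherification of the sodium alkoxide protects the 3-OH, which would otherwise compete for the aldehyde acetal in step 7 and trap the cation in step 8.

Step 4
Reactants: 4 8-bromo-3,5,7,3',4'-penta-O-benzyl-(−)-epicatechin
Product: 5 8-bromo-3,5,7,3',4'-penta-O-benzyl-4β-(2-ethoxyethoxy)epicatechin (3,4-trans)
Conditions: DDQ (2 equiv), 2-ethoxyethanol (5 equiv), CH2Cl2, rt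
Reagents that add atoms: 2-ethoxyethanol, CCOCCO
Why: DDQ-mediated oxidative benzylic C–H alkoxylation: hydride abstraction from C4 gives a cation stabilised by the 5,7-dioxygenated A ring, which the alcohol should trap anti to the 3-benzyloxy group (4β); the C4 configuration is of no consequence because step 5 passes through the same cation.

Step 5
Reactants: 5 8-bromo-3,5,7,3',4'-penta-O-benzyl-4β-(2-ethoxyethoxy)epicatechin; 6 1-[2,4-bis(benzyloxy)-6-hydroxyphenyl]ethanone
Product: 7 3'-(8-bromo-penta-O-benzylepicatechin-4β-yl)-4',6'-bis(benzyloxy)-2'-hydroxyacetophenone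
Conditions: 6 (3 equiv), TMSOTf (0.3 equiv), 4 Å MS, CH2Cl2, −78 → −30 °C
Reagents that add atoms: none
Why: Friedel–Crafts-type flavanylation as used for interflavan bonds: TMSOTf ionises the C4 ether, the phenol ring of 6 should attack through the carbon ortho to its free OH (less hindered than the site between two benzyloxy groups and also reachable by O-alkylation and O→C shift), and the new C4 centre is set 4β, trans to 3-OBn, because the cis 2-aryl and 3-benzyloxy groups shield the α-face.

Step 6
Reactants: 7 3'-(8-bromo-penta-O-benzylepicatechin-4β-yl)-4',6'-bis(benzyloxy)-2'-hydroxyacetophenone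
Product: 10 α-ketol 3'-(8-bromo-penta-O-benzylepicatechin-4β-yl)-4',6'-bis(benzyloxy)-2',ω-dihydroxyacetophenone, via bis-TMS enol ether 8 (not isolated), via bis-silylated ketol 9 (not isolated)
Conditions: TMSOTf (2.5 equiv), Et3N, CH2Cl2, 0 °C; NaHCO3 wash; mCPBA (1.1 equiv), NaHCO3, CH2Cl2, −20 °C; aq. citric acid, THF, rt
Reagents that add atoms: meta-chloroperbenzoic acid, OOC(=O)c1cccc(Cl)c1
Why: Rubottom oxidation: soft enolisation gives the silyl enol ether (the phenol is silylated as well), mCPBA epoxidises this most electron-rich alkene, the silyloxy epoxide rearranges by 1,4-silyl shift, and mild acid removes both silyl groups to give the α-ketol.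

Step 7
Reactants: 10 α-ketol from step 6; 11 3,4-bis(benzyloxy)benzaldehyde
Product: 13 2-[3,4-bis(benzyloxy)phenyl]-6,8-bis(benzyloxy)-9-(8-bromo-penta-O-benzylepicatechin-4β-yl)-4H-1,3-benzodioxepin-5-one (acetal carbon as epimer mixture), via dimethyl acetal 12 (not isolated)
Conditions: 11, HC(OMe)3, TsOH (cat.), MeOH, rt, evaporate; then 10, PPTS (cat.), toluene, 5 Å MS, 45 °C
Reagents that add atoms: none
Why: Acid-catalysed transacetalisation of the phenol/primary-alcohol pair by the dimethyl acetal made in the flask should close the seven-membered aryl alkyl acetal, driven by removal of methanol; the acetal carbon forms as an epimer mixture, which does not matter because this centre becomes planar in step 8.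

Step 8
Reactants: 13 benzodioxepinone acetal from step 7
Product: 15 8-(8-bromo-penta-O-benzylepicatechin-4β-yl)-5,7,3',4'-tetra-O-benzyl-(2R,3R)-taxifolin, via ring-opened oxocarbenium enediol 14 (not isolated)
Conditions: 3,3'-bis(2,4,6-triisopropylphenyl)-BINOL N-triflylphosphoramide (10 mol%, enantiomer chosen for the configuration of 15), toluene (0.01 M), 5 Å MS, −20 → 0 °C
Reagents that add atoms: none
Why: Proposed new method: the chiral acid should protonate the acetal oxygen O3 and cleave C2–O3, giving an ion pair of the O1-aryl oxocarbenium ion at C2 (further stabilised by the 4'-benzyloxy group) with the chiral phosphoramide anion, while the released α-ketol tautomerises to its enediol (14), whose C3 then attacks C2 in a ring-contractive formal [1,2] O→C shift. The closest known reaction types are the Petasis–Ferrier rearrangement with its chiral-phosphoric-acid variants (acetal ionisation, then enol–oxocarbenium recombination) and the silyl-enol-ether Prins closure of tetrahydropyran-4-ones, neither shown for an α-ketol acetal or for an aryl oxocarbenium ion closing a chroman-4-one. The pyranone ring closes in a 6-(enolendo)-endo-trig mode. C2 is set by the chiral counter-anion, which selects the face of the planar cation (reagent control, reinforced or opposed by the neighbouring flavan-4-yl group, the two outcomes being separable diastereomers), and C3 follows from C2 because the half-chair transition state and the enolisable product both place 2-aryl and 3-OH trans-diequatorial. The step needs ionisation at C2–O3 rather than C2–O1 and attack by C3 rather than C4: cleavage of C2–O1 is reversible and unproductive because its cation carries C3 directly on the oxocarbenium oxygen, and attack by C4 would be a 5-endo closure to a quaternary centre. The nine benzyl ethers are not at the acetal oxidation level and should stay untouched.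

Step 9
Reactants: 15 protected dimer from step 8
Product: 16 epicatechin-(4β→8)-(2R,3R)-taxifolin (CNP0210692.1)
Conditions: H2 (1 atm), 20% Pd(OH)2/C, NaOAc (1.1 equiv), THF/MeOH/H2O, rt
Reagents that add atoms: none
Why: Heterogeneous hydrogenolysis should cleave all nine O-benzyl groups and the aryl C–Br bond while the aryl ketone, the C2–O1 bonds and the interflavan C4–C8 bond are retained, as in standard procyanidin and taxifolin deprotections; acetate buffers the hydrogen bromide.

Compound list
1 | (−)-epicatechin, (2R,3R)-2-(3,4-dihydroxyphenyl)chromane-3,5,7-triol | C1c2c(O)cc(O)cc2O[C@H](c2ccc(O)c(O)c2)[C@@H]1O | starting material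
2 | 5,7,3',4'-tetra-O-benzyl-(−)-epicatechin (2R,3R) | C1c2c(OCc3ccccc3)cc(OCc3ccccc3)cc2O[C@H](c2ccc(OCc3ccccc3)c(OCc3ccccc3)c2)[C@@H]1O | intermediate
3 | 8-bromo-5,7,3',4'-tetra-O-benzyl-(−)-epicatechin (2R,3R) | C1c2c(OCc3ccccc3)cc(OCc3ccccc3)c(Br)c2O[C@H](c2ccc(OCc3ccccc3)c(OCc3ccccc3)c2)[C@@H]1O | intermediate
4 | 8-bromo-3,5,7,3',4'-penta-O-benzyl-(−)-epicatechin (2R,3R) | C1c2c(OCc3ccccc3)cc(OCc3ccccc3)c(Br)c2O[C@H](c2ccc(OCc3ccccc3)c(OCc3ccccc3)c2)[C@@H]1OCc1ccccc1 | intermediate
5 | 8-bromo-3,5,7,3',4'-penta-O-benzyl-4β-(2-ethoxyethoxy)epicatechin (2,3-cis, 3,4-trans) | CCOCCO[C@H]1c2c(OCc3ccccc3)cc(OCc3ccccc3)c(Br)c2O[C@H](c2ccc(OCc3ccccc3)c(OCc3ccccc3)c2)[C@@H]1OCc1ccccc1 | intermediate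
6 | 1-[2,4-bis(benzyloxy)-6-hydroxyphenyl]ethanone | CC(=O)c1c(O)cc(OCc2ccccc2)cc1OCc1ccccc1 | starting material
7 | 3'-(8-bromo-penta-O-benzylepicatechin-4β-yl)-4',6'-bis(benzyloxy)-2'-hydroxyacetophenone | CC(=O)c1c(OCc2ccccc2)cc(OCc2ccccc2)c([C@H]2c3c(OCc4ccccc4)cc(OCc4ccccc4)c(Br)c3O[C@H](c3ccc(OCc4ccccc4)c(OCc4ccccc4)c3)[C@@H]2OCc2ccccc2)c1O | intermediate
8 | bis-TMS enol ether of 7 (phenol and enol oxygen silylated) | C=C(O[Si](C)(C)C)c1c(OCc2ccccc2)cc(OCc2ccccc2)c([C@H]2c3c(OCc4ccccc4)cc(OCc4ccccc4)c(Br)c3O[C@H](c3ccc(OCc4ccccc4)c(OCc4ccccc4)c3)[C@@H]2OCc2ccccc2)c1O[Si](C)(C)C | intermediate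
9 | bis-silylated ketol (phenol and primary alcohol as TMS ethers) | C[Si](C)(C)OCC(=O)c1c(OCc2ccccc2)cc(OCc2ccccc2)c([C@H]2c3c(OCc4ccccc4)cc(OCc4ccccc4)c(Br)c3O[C@H](c3ccc(OCc4ccccc4)c(OCc4ccccc4)c3)[C@@H]2OCc2ccccc2)c1O[Si](C)(C)C | intermediate
10 | α-ketol, 3'-(8-bromo-penta-O-benzylepicatechin-4β-yl)-4',6'-bis(benzyloxy)-2',ω-dihydroxyacetophenone | OCC(=O)c1c(OCc2ccccc2)cc(OCc2ccccc2)c([C@H]2c3c(OCc4ccccc4)cc(OCc4ccccc4)c(Br)c3O[C@H](c3ccc(OCc4ccccc4)c(OCc4ccccc4)c3)[C@@H]2OCc2ccccc2)c1O | intermediate
11 | 3,4-bis(benzyloxy)benzaldehyde | O=Cc1ccc(OCc2ccccc2)c(OCc2ccccc2)c1 | starting material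
12 | 3,4-bis(benzyloxy)benzaldehyde dimethyl acetal | COC(OC)c1ccc(OCc2ccccc2)c(OCc2ccccc2)c1 | intermediate
13 | 2-[3,4-bis(benzyloxy)phenyl]-6,8-bis(benzyloxy)-9-(8-bromo-penta-O-benzylepicatechin-4β-yl)-4H-1,3-benzodioxepin-5-one (acetal carbon undefined) | O=C1COC(c2ccc(OCc3ccccc3)c(OCc3ccccc3)c2)Oc2c([C@H]3c4c(OCc5ccccc5)cc(OCc5ccccc5)c(Br)c4O[C@H](c4ccc(OCc5ccccc5)c(OCc5ccccc5)c4)[C@@H]3OCc3ccccc3)c(OCc3ccccc3)cc(OCc3ccccc3)c21 | intermediate
14 | ring-opened O1-aryl oxocarbenium ion with pendant enediol (cation of the ion pair with the catalyst anion) | OC=C(O)c1c(OCc2ccccc2)cc(OCc2ccccc2)c([C@H]2c3c(OCc4ccccc4)cc(OCc4ccccc4)c(Br)c3O[C@H](c3ccc(OCc4ccccc4)c(OCc4ccccc4)c3)[C@@H]2OCc2ccccc2)c1[O+]=Cc1ccc(OCc2ccccc2)c(OCc2ccccc2)c1 | intermediate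
15 | 8-(8-bromo-penta-O-benzylepicatechin-4β-yl)-5,7,3',4'-tetra-O-benzyl-(2R,3R)-taxifolin (2,3-trans, free 3-OH) | O=C1c2c(OCc3ccccc3)cc(OCc3ccccc3)c([C@H]3c4c(OCc5ccccc5)cc(OCc5ccccc5)c(Br)c4O[C@H](c4ccc(OCc5ccccc5)c(OCc5ccccc5)c4)[C@@H]3OCc3ccccc3)c2O[C@H](c2ccc(OCc3ccccc3)c(OCc3ccccc3)c2)[C@H]1O | intermediate
16 | epicatechin-(4β→8)-(2R,3R)-taxifolin, CNP0210692.1 | O=C1c2c(O)cc(O)c([C@H]3c4c(O)cc(O)cc4O[C@H](c4ccc(O)c(O)c4)[C@@H]3O)c2O[C@H](c2ccc(O)c(O)c2)[C@H]1O | target

Total step count: 9. Longest linear sequence: 9 steps (1 → 16); 6 and 11 are bought.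

Steps most likely to fail

Step 8 (proposed new method). The ring-opened ion pair may simply re-close to the acetal without enolisation and C–C bond formation, or the chiral anion may fail to override the facial bias of the neighbouring flavan unit. The fallback uses known chemistry and sets out from ketol 10 and aldehyde 11. A direct asymmetric aldol addition of the α-hydroxy ketone (dinuclear Zn–ProPhenol, Et2Zn, 4 Å MS, THF, −20 °C) should give the syn-α,β-dihydroxy ketone F1, with the ligand antipode chosen for the (R)-carbinol next to the ketone. Intramolecular Mitsunobu etherification (PPh3, DIAD, THF, 0 °C) then lets the phenol displace the benzylic hydroxyl with inversion to give the 2,3-trans ring. The fallback comes back to the route at 15.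

Step 5. The acyl-deactivated phenol 6 may react too slowly, so that the cation from 5 decomposes, or attack may occur para to the hydroxyl. The fallback sets out from 5 and uses the more nucleophilic 3,5-bis(benzyloxy)phenol under the same TMSOTf conditions to give the ortho-flavanylated phenol F2. Phenol-directed ortho-acetylation (Ac2O, BF3·OEt2, CH2Cl2, 0 °C, Fries-type through the aryl acetate) then installs the acetyl group; the bromine-capped upper A ring is inert. The fallback comes back at 7.

Step 7. Closure of the seven-membered aryl alkyl acetal at the hindered, hydrogen-bonded phenol may stall at the open mixed acetal, or the acetal may rearrange prematurely without stereocontrol. The fallback sets out from 10. Selective O-alkylation of the phenol with 3,4-bis(benzyloxy)benzyl chloride (K2CO3, KI cat., acetone) gives the aryl benzyl ether F3. DDQ (CH2Cl2, 4 Å MS, 0 °C) then oxidises the electron-rich benzylic position, and the primary hydroxyl traps the cation (oxidative acetal formation of the Oikawa–Yonemitsu type). The fallback comes back at 13.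

Further compounds
F1 | step 8 | syn-diol, (2R,3S)-3-[3,4-bis(benzyloxy)phenyl]-2,3-dihydroxy-1-[4,6-bis(benzyloxy)-3-(8-bromo-penta-O-benzylepicatechin-4β-yl)-2-hydroxyphenyl]propan-1-one | O=C([C@H](O)[C@@H](O)c1ccc(OCc2ccccc2)c(OCc2ccccc2)c1)c1c(OCc2ccccc2)cc(OCc2ccccc2)c([C@H]2c3c(OCc4ccccc4)cc(OCc4ccccc4)c(Br)c3O[C@H](c3ccc(OCc4ccccc4)c(OCc4ccccc4)c3)[C@@H]2OCc2ccccc2)c1O
F2 | step 5 | 2-(8-bromo-penta-O-benzylepicatechin-4β-yl)-3,5-bis(benzyloxy)phenol | Oc1cc(OCc2ccccc2)cc(OCc2ccccc2)c1[C@H]1c2c(OCc3ccccc3)cc(OCc3ccccc3)c(Br)c2O[C@H](c2ccc(OCc3ccccc3)c(OCc3ccccc3)c2)[C@@H]1OCc1ccccc1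
F3 | step 7 | 2'-O-[3,4-bis(benzyloxy)benzyl] ether of ketol 10 | OCC(=O)c1c(OCc2ccccc2)cc(OCc2ccccc2)c([C@H]2c3c(OCc4ccccc4)cc(OCc4ccccc4)c(Br)c3O[C@H](c3ccc(OCc4ccccc4)c(OCc4ccccc4)c3)[C@@H]2OCc2ccccc2)c1OCc1ccc(OCc2ccccc2)c(OCc2ccccc2)c1
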